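Everything rests on assembling ring B last from open-chain pieces instead of joining two finished arenes through a hindered diaryl ether. Ring B is a hexasubstituted benzene; four adjacent ring carbons, bearing in turn the ether oxygen, a hydroxyl, the methyl and a second hydroxyl, are a masked 4-aryloxy-2-methylacetoacetate, and the remaining two carry the phthalide carbons. The precursor is therefore a 4-aryloxy-1-methoxy-2-methyl-1,3-bis(trimethylsilyloxy)buta-1,3-diene grown on the ring A salicylate oxygen. One (4+2) cycloaddition–aromatisation with a 4-silyloxybut-2-ynoate forms both ring B C–C bonds that flank the phthalide carbons. Two lactonisations, debenzylation and a closing enantioselective enzymatic hydroxylation of the phthalide CH2 finish the synthesis.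

Key step: step 11

Assumption: the only stereocentre is the lactol carbon of the hydroxyphthalide, R as drawn; such lactols can epimerise through the ring-opened formyl acid, so it is created in the last step and the product is to be isolated cold, near neutral pH and without base.

Remark: species that are only generated and consumed in situ as reagent states of a numbered compound (phenoxides, enolates, the lithium acetylide, the Vilsmeier iminium salt, the O-acylisourea, allylpalladium complexes) are not numbered.

Step 1
Reactants: 1 3,4,5-trimethoxytoluene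
Product: 2 2,3,4-trimethoxy-6-methylbenzaldehyde
Conditions: POCl3, DMF, 0 → 80 °C; aq. NaOAc
Reagents that add atoms: N,N-dimethylformamide CN(C)C=O; water O
Why: Vilsmeier–Haack formylation of an electron-rich arene; the two free ring positions are equivalent, each ortho and para to methoxy groups, so a single aldehyde should result.

Step 2
Reactants: 2 2,3,4-trimethoxy-6-methylbenzaldehyde
Product: 3 2,3-dihydroxy-4-methoxy-6-methylbenzaldehyde
Conditions: BCl3 (2.5 equiv), CH2Cl2, −10 °C → rt; H2O
Reagents that add atoms: none
Why: Chelation-directed ether cleavage: BCl3 bound to the formyl oxygen removes the ortho methyl ether and the resulting aryloxyboron chloride relays cleavage to the adjacent methoxy group, whereas the para methoxy group cannot chelate and should survive.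

Step 3
Reactants: 3 2,3-dihydroxy-4-methoxy-6-methylbenzaldehyde
Product: 4 3-(benzyloxy)-2-hydroxy-4-methoxy-6-methylbenzaldehyde
Conditions: NaH (2.2 equiv), DMF, 0 °C → rt; BnBr (1.0 equiv); aq. HCl
Reagents that add atoms: benzyl bromide BrCc1ccccc1
Why: Williamson etherification of the dianion: the C-2 phenoxide is delocalised into and chelated with the formyl group, so the single equivalent of benzyl bromide should be taken by the more basic C-3 phenoxide.

Step 4
Reactants: 4 3-(benzyloxy)-2-hydroxy-4-methoxy-6-methylbenzaldehyde
Product: 5 3-(benzyloxy)-2-hydroxy-4-methoxy-6-methylbenzoic acid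
Conditions: NaClO2, NaH2PO4, 2-methylbut-2-ene, t-BuOH–H2O, rt
Reagents that add atoms: sodium chlorite [Na+].[O-]Cl=O
Why: Pinnick (chlorite) oxidation converts the aldehyde into the acid under buffered conditions, 2-methylbut-2-ene trapping hypochlorous acid so that the electron-rich ring is not chlorinated.

Step 5
Reactants: 5 3-(benzyloxy)-2-hydroxy-4-methoxy-6-methylbenzoic acid
Product: 6 allyl 3-(benzyloxy)-2-hydroxy-4-methoxy-6-methylbenzoate (ring A salicylate)
Conditions: allyl bromide, KHCO3, DMF, rt
Reagents that add atoms: allyl bromide C=CCBr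
Why: Carboxylate alkylation (SN2) with hydrogencarbonate as base leaves the chelated phenol untouched; the allyl ester is chosen because this di-ortho-substituted benzoate can later be unmasked by zerovalent palladium without saponification.

Step 6
Reactants: 7 methyl 2-methylacetoacetate (methyl 2-methyl-3-oxobutanoate, racemic)
Product: 9 methyl 4-bromo-2-methyl-3-oxobutanoate (racemic), via methyl 2-bromo-2-methyl-3-oxobutanoate 8 (not isolated)
Conditions: Br2 (1.0 equiv), CHCl3, 0 °C → rt, 16 h; air purge
Reagents that add atoms: bromine BrBr
Why: Acid-catalysed α-bromination of the keto ester gives first the 2-bromo compound, which the hydrogen bromide formed equilibrates by bromine transfer through the enols to the more stable terminal bromomethyl ketone.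

Step 7
Reactants: 6 allyl 3-(benzyloxy)-2-hydroxy-4-methoxy-6-methylbenzoate; 9 methyl 4-bromo-2-methyl-3-oxobutanoate
Product: 10 methyl 4-[2-[(allyloxy)carbonyl]-6-(benzyloxy)-5-methoxy-3-methylphenoxy]-2-methyl-3-oxobutanoate (racemic at C-2)
Conditions: K2CO3, NaI (cat.), acetone, rt → 50 °C
Reagents that add atoms: none
Why: Williamson etherification of the salicylate phenoxide with a reactive α-bromo ketone; the C-2 methyl group slows C-alkylation of the keto ester enolate, and under carbonate only C-2 is enolised, so the carbon next to the new ether never becomes a nucleophile toward the neighbouring ester.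

Step 8
Reactants: 10 methyl 4-aryloxy-2-methyl-3-oxobutanoate (aryl = ring A unit)
Product: 11 methyl 4-[2-[(allyloxy)carbonyl]-6-(benzyloxy)-5-methoxy-3-methylphenoxy]-2-methyl-3-(trimethylsilyloxy)but-2-enoate (E/Z mixture)
Conditions: TMSCl, Et3N, toluene, rt; filtration under argon
Reagents that add atoms: chlorotrimethylsilane C[Si](C)(C)Cl
Why: Silyl enol ether formation with an amine base under equilibrating conditions gives the ester-conjugated enol ether, the usual first stage of bis(silyloxy)diene synthesis from 2-alkylacetoacetates.

Step 9
Reactants: 11 mono(silyl enol ether)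
Product: 12 allyl 3-(benzyloxy)-4-methoxy-2-{[4-methoxy-3-methyl-2,4-bis(trimethylsilyloxy)buta-1,3-dien-1-yl]oxy}-6-methylbenzoate (the 4-aryloxy-1-methoxy-2-methyl-1,3-bis(trimethylsilyloxy)buta-1,3-diene; aryloxy-bearing double bond expected Z, ketene acetal geometry immaterial)
Conditions: TMSCl, THF, −78 °C; LiN(i-Pr)2 (LDA) added slowly (internal quench), −78 → 0 °C; pentane, filtration under argon; used crude
Reagents that add atoms: chlorotrimethylsilane C[Si](C)(C)Cl
Why: Vinylogous (γ) deprotonation and O-silylation of the resulting ester dienolate give the 1,3-bis(silyloxy)diene; TMSCl is present from the start so that the dienolate is trapped before it can add to the neighbouring allyl ester, and the Z geometry (aryloxy cis to silyloxy) should be favoured on steric grounds.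

Step 10
Reactants: 13 tert-butyldimethyl(prop-2-yn-1-yloxy)silane
Product: 14 methyl 4-(tert-butyldimethylsilyloxy)but-2-ynoate
Conditions: n-BuLi, THF, −78 °C; ClCO2Me, −78 → 0 °C
Reagents that add atoms: methyl chloroformate COC(=O)Cl
Why: Deprotonation of the terminal alkyne and acylation of the lithium acetylide with a chloroformate is the standard synthesis of alk-2-ynoates.

Step 11
Reactants: 12 aryloxy bis(silyloxy)diene; 14 methyl 4-(tert-butyldimethylsilyloxy)but-2-ynoate
Product: 17 allyl 3-(benzyloxy)-2-[2-{[(tert-butyldimethylsilyl)oxy]methyl}-4,6-dihydroxy-3-(methoxycarbonyl)-5-methylphenoxy]-4-methoxy-6-methylbenzoate, via cyclohexa-1,4-diene cycloadduct 15 (not isolated), via ring B mono(trimethylsilyl) ether 16 (not isolated)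
Conditions: 14 (2.5 equiv), toluene (2 M) or neat, 100–110 °C, sealed tube, argon, 24–48 h; then MeOH, citric acid (cat.), 0 °C
Reagents that add atoms: none
Why: The three oxygen donors polarise the diene so that its aryloxy-bearing terminus (β to the inner silyloxy group, vinylogous to the ketene acetal) is the nucleophilic end, and the ynoate is electrophilic at the carbon bearing CH2OTBS; these carbons bond first, in an asynchronous Diels–Alder or a Mukaiyama–Michael-type event, and the ketene acetal carbon then bonds to the ester-bearing alkyne carbon. Ring B thus closes in the (4+2) mode, four ring atoms from the diene and two from the alkyne, giving cyclohexa-1,4-diene 15; in the stepwise limit the closure is attack of the allenoate carbon on the O,O-stabilised cation. Expulsion of MeOSiMe3 from the ketal carbon and enolisation of the hydrogen at the aryloxy-bearing carbon aromatise 15 to 16, and methanolysis frees the second hydroxyl. The closest known reaction type is the Diels–Alder/aromatisation of 1-alkoxy-1,3-bis(silyloxy)buta-1,3-dienes with alkynoates to hydroxybenzoates. No stereocentre is formed. The step needs one regiochemistry (ester next to the new hydrogen-bonded hydroxyl, CH2O next to the ether oxygen), which the matched push–pull polarisation secures, and it needs the ether oxygen to stay on the ring, which holds because only the ketal carbon carries a group that can leave on aromatisation.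

Step 12
Reactants: 17 ring B diaryl ether diol
Product: 19 allyl 3-(benzyloxy)-2-[(5,7-dihydroxy-6-methyl-1-oxo-1,3-dihydro-2-benzofuran-4-yl)oxy]-4-methoxy-6-methylbenzoate, via hydroxymethyl diester 18 (not isolated)
Conditions: TsOH·H2O (cat.), MeOH–CH2Cl2, rt → 40 °C
Reagents that add atoms: none
Why: Acid-catalysed methanolysis removes the primary silyl ether and the freed benzylic hydroxyl closes onto the adjacent methyl ester (five-membered lactonisation, 5-exo-trig at the ester carbonyl) to give the phthalide, while the hindered allyl ester and the benzyl ether are inert.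

Step 13
Reactants: 19 phthalide allyl ester
Product: 20 3-(benzyloxy)-2-[(5,7-dihydroxy-6-methyl-1-oxo-1,3-dihydro-2-benzofuran-4-yl)oxy]-4-methoxy-6-methylbenzoic acid
Conditions: Pd(PPh3)4 (5 mol %), morpholine, THF, rt; aq. citric acid
Reagents that add atoms: none
Why: Tsuji–Trost deallylation: zerovalent palladium ionises the allyl ester and morpholine traps the allyl fragment, releasing the hindered acid under neutral conditions that spare the phthalide, the phenols and the benzyl ether.

Step 14
Reactants: 20 hydroxy acid
Product: 21 benzyl-protected depsidone phthalide (seven-membered lactone between the ring A carboxyl and the ring B hydroxyl next to the ether oxygen; ring A carries OBn next to the ether oxygen, then OMe, H and Me; ring B carries Me, the hydrogen-bonded OH and the fused phthalide with its CH2 next to the ether-bearing carbon)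
Conditions: DCC, DMAP (cat.), CH2Cl2 (0.005 M), 0 °C → rt
Reagents that add atoms: none
Why: Carbodiimide (Steglich-type) lactonisation at high dilution: only the ring B hydroxyl next to the ether oxygen can reach the activated carboxyl (7-exo-trig closure of the depsidone ring), the other hydroxyl being remote and hydrogen-bonded to the phthalide carbonyl.

Step 15
Reactants: 21 benzyl-protected depsidone phthalide
Product: 22 depsidone phthalide with free ring A hydroxyl (21 with OBn replaced by OH)
Conditions: H2 (1 atm), Pd/C (10 wt %), EtOAc, rt
Reagents that add atoms: none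
Why: Hydrogenolysis of the aryl benzyl ether over palladium; the phthalide C–O bond lies in the plane of its arene and is therefore poorly activated as a benzylic bond, and the aryl ester lactone is not reduced.

Step 16
Reactants: 22 depsidone phthalide
Product: 23 target, the R lactol (22 with the phthalide CH2 converted into (R)-CH(OH))
Conditions: unspecific peroxygenase (EC 1.11.2.1, recombinant Agrocybe aegerita enzyme or homologue, variant chosen by screening for the R lactol), H2O2 (slow feed), sodium ascorbate (additive), potassium phosphate buffer pH 6.5–MeCN (4:1), 20 °C; EtOAc extraction at 0 °C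
Reagents that add atoms: hydrogen peroxide OO
Why: Proposed new method: the heme-thiolate peroxygenase, activated by H2O2 to its oxoiron porphyrin radical cation (tetravalent iron), should abstract one of the two enantiotopic benzylic O–CH2 hydrogens of the phthalide and return OH by rebound with retention, so that the chiral active site, chosen by screening, sets the R lactol centre directly; the closest known reaction types are peroxygenase-catalysed enantioselective benzylic hydroxylation of alkylbenzenes and α-hydroxylation of benzylic ethers to hemiacetals, and ascorbate is added to return phenoxyl radicals to phenols.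

Compound list

1 | 3,4,5-trimethoxytoluene | COc1cc(C)cc(OC)c1OC | starting material
2 | 2,3,4-trimethoxy-6-methylbenzaldehyde | COc1cc(C)c(C=O)c(OC)c1OC | intermediate
3 | 2,3-dihydroxy-4-methoxy-6-methylbenzaldehyde | COc1cc(C)c(C=O)c(O)c1O | intermediate
4 | 3-(benzyloxy)-2-hydroxy-4-methoxy-6-methylbenzaldehyde | COc1cc(C)c(C=O)c(O)c1OCc1ccccc1 | intermediate
5 | 3-(benzyloxy)-2-hydroxy-4-methoxy-6-methylbenzoic acid | COc1cc(C)c(C(=O)O)c(O)c1OCc1ccccc1 | intermediate
6 | allyl 3-(benzyloxy)-2-hydroxy-4-methoxy-6-methylbenzoate | COc1cc(C)c(C(=O)OCC=C)c(O)c1OCc1ccccc1 | intermediate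
7 | methyl 2-methylacetoacetate (racemic) | COC(=O)C(C)C(C)=O | starting material
8 | methyl 2-bromo-2-methyl-3-oxobutanoate (racemic) | COC(=O)C(C)(Br)C(C)=O | intermediate (not isolated)
9 | methyl 4-bromo-2-methyl-3-oxobutanoate (racemic) | COC(=O)C(C)C(=O)CBr | intermediate
10 | methyl 4-[2-[(allyloxy)carbonyl]-6-(benzyloxy)-5-methoxy-3-methylphenoxy]-2-methyl-3-oxobutanoate (racemic) | COC(=O)C(C)C(=O)COc1c(C(=O)OCC=C)c(C)cc(OC)c1OCc1ccccc1 | intermediate
11 | methyl 4-[2-[(allyloxy)carbonyl]-6-(benzyloxy)-5-methoxy-3-methylphenoxy]-2-methyl-3-(trimethylsilyloxy)but-2-enoate (E/Z mixture) | COC(=O)C(C)=C(O[Si](C)(C)C)COc1c(C(=O)OCC=C)c(C)cc(OC)c1OCc1ccccc1 | intermediate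
12 | allyl 3-(benzyloxy)-4-methoxy-2-{[4-methoxy-3-methyl-2,4-bis(trimethylsilyloxy)buta-1,3-dien-1-yl]oxy}-6-methylbenzoate (geometric isomers, aryloxy-bearing double bond expected Z) | COC(O[Si](C)(C)C)=C(C)C(O[Si](C)(C)C)=COc1c(C(=O)OCC=C)c(C)cc(OC)c1OCc1ccccc1 | intermediate
13 | tert-butyldimethyl(prop-2-yn-1-yloxy)silane | C#CCO[Si](C)(C)C(C)(C)C | starting material
14 | methyl 4-(tert-butyldimethylsilyloxy)but-2-ynoate | COC(=O)C#CCO[Si](C)(C)C(C)(C)C | intermediate
15 | methyl 3-aryloxy-2-{[(tert-butyldimethylsilyl)oxy]methyl}-6-methoxy-5-methyl-4,6-bis(trimethylsilyloxy)cyclohexa-1,4-diene-1-carboxylate (aryl = ring A unit; diastereomer mixture) | COC(=O)C1=C(CO[Si](C)(C)C(C)(C)C)C(Oc2c(C(=O)OCC=C)c(C)cc(OC)c2OCc2ccccc2)C(O[Si](C)(C)C)=C(C)C1(OC)O[Si](C)(C)C | intermediate (not isolated)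
16 | 17 carrying a trimethylsilyl group on the ring B hydroxyl next to the ether oxygen | COC(=O)c1c(O)c(C)c(O[Si](C)(C)C)c(Oc2c(C(=O)OCC=C)c(C)cc(OC)c2OCc2ccccc2)c1CO[Si](C)(C)C(C)(C)C | intermediate (not isolated)
17 | allyl 3-(benzyloxy)-2-[2-{[(tert-butyldimethylsilyl)oxy]methyl}-4,6-dihydroxy-3-(methoxycarbonyl)-5-methylphenoxy]-4-methoxy-6-methylbenzoate | COC(=O)c1c(O)c(C)c(O)c(Oc2c(C(=O)OCC=C)c(C)cc(OC)c2OCc2ccccc2)c1CO[Si](C)(C)C(C)(C)C | intermediate
18 | allyl 3-(benzyloxy)-2-[4,6-dihydroxy-2-(hydroxymethyl)-3-(methoxycarbonyl)-5-methylphenoxy]-4-methoxy-6-methylbenzoate | COC(=O)c1c(O)c(C)c(O)c(Oc2c(C(=O)OCC=C)c(C)cc(OC)c2OCc2ccccc2)c1CO | intermediate (not isolated)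
19 | allyl 3-(benzyloxy)-2-[(5,7-dihydroxy-6-methyl-1-oxo-1,3-dihydro-2-benzofuran-4-yl)oxy]-4-methoxy-6-methylbenzoate | C=CCOC(=O)c1c(C)cc(OC)c(OCc2ccccc2)c1Oc1c(O)c(C)c(O)c2c1COC2=O | intermediate
20 | 3-(benzyloxy)-2-[(5,7-dihydroxy-6-methyl-1-oxo-1,3-dihydro-2-benzofuran-4-yl)oxy]-4-methoxy-6-methylbenzoic acid | OC(=O)c1c(C)cc(OC)c(OCc2ccccc2)c1Oc1c(O)c(C)c(O)c2c1COC2=O | intermediate
21 | benzyl-protected depsidone phthalide | COc1cc(C)c2c(c1OCc1ccccc1)Oc1c(c(C)c(O)c3c1COC3=O)OC2=O | intermediate
22 | depsidone phthalide with free ring A hydroxyl | COc1cc(C)c2c(c1O)Oc1c(c(C)c(O)c3c1COC3=O)OC2=O | intermediate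
23 | (R)-hydroxyphthalide depsidone CNP0211607.1 | COc1cc(C)c2c(c1O)Oc1c(c(C)c(O)c3c1[C@H](O)OC3=O)OC2=O | target

Total step count: 16. Longest linear sequence: 14 steps (steps 1–5, 7–9, 11–16).

Steps most likely to fail

Step 16. The enzyme may fail to bind or turn over this bulky, poorly soluble substrate. One-electron oxidation of the free phenols may divert material into oligomers. Overoxidation, or weak discrimination between the two benzylic hydrogens, may erode the outcome. The fallback uses known chemistry only and brings the lactol carbon in at the aldehyde oxidation level. It sets out from diene 12. Commercial 3,3-diethoxyprop-1-yne is lithiated (n-BuLi, THF, −78 °C) and acylated with di-tert-butyl dicarbonate to tert-butyl 4,4-diethoxybut-2-ynoate F1. This is heated with 12 as in step 11 and worked up with neutral methanol to give allyl 3-(benzyloxy)-2-[3-(tert-butoxycarbonyl)-2-(diethoxymethyl)-4,6-dihydroxy-5-methylphenoxy]-4-methoxy-6-methylbenzoate F2. Deallylation (Pd(PPh3)4, morpholine) gives the benzoic acid F3, DCC lactonisation gives the acetal depsidone F4, and hydrogenolysis (H2, Pd/C, EtOAc with a trace of Et3N) gives the phenol F5. Aqueous trifluoroacetic acid then removes the tert-butyl ester and the acetal, and the resulting 2-formylbenzoic acid should close spontaneously to the racemic hydroxyphthalide F6. The enantiomers are separated by preparative chromatography on a polysaccharide chiral stationary phase (neutral eluent, low temperature). The unwanted antipode is re-equilibrated through the open formyl acid with a trace of amine and recycled. The R enantiomer is target 23, where the fallback rejoins the route.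

Step 11. Thermal breakdown of the tetrasubstituted diene (silyl migration, protodesilylation) may outrun its addition to the singly activated, β-substituted alkyne, or a Michael-type adduct may fail to ring-close. The fallback replaces the ester-activated dienophile by the far more electrophilic aldehyde and adjusts the oxidation level afterwards. It sets out from diene 12. Silyl ether 13 is lithiated and formylated with DMF to 4-(tert-butyldimethylsilyloxy)but-2-ynal F7. This should add to 12 without catalyst between −20 °C and room temperature, with the same regiochemistry; no Lewis acid is used, so that cycloaddition at the C=O group stays slow. Aromatisation and methanolysis should then give allyl 3-(benzyloxy)-2-[2-{[(tert-butyldimethylsilyl)oxy]methyl}-3-formyl-4,6-dihydroxy-5-methylphenoxy]-4-methoxy-6-methylbenzoate F8. Pinnick oxidation gives the corresponding ring B carboxylic acid F9. TsOH in methanol removes the silyl group and lactonises the hydroxy acid, returning to the route at phthalide 19.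

Step 9. The lithium dienolate may add to the neighbouring allyl ester (Dieckmann-type closure to a benzofuranone) or be silylated on carbon, and the diene may hydrolyse during isolation. The fallback avoids any carbanion. It sets out from keto ester 10, which is silylated twice on oxygen by soft enolisation (TMSOTf, Et3N, Et2O, 0 °C; silylation of the carbonyl oxygens followed by amine deprotonation). It comes back at diene 12, bypassing 11, and makes no new compound.

Further compounds

F1 | step 16 | tert-butyl 4,4-diethoxybut-2-ynoate | CCOC(OCC)C#CC(=O)OC(C)(C)C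
F2 | step 16 | allyl 3-(benzyloxy)-2-[3-(tert-butoxycarbonyl)-2-(diethoxymethyl)-4,6-dihydroxy-5-methylphenoxy]-4-methoxy-6-methylbenzoate | C=CCOC(=O)c1c(C)cc(OC)c(OCc2ccccc2)c1Oc1c(O)c(C)c(O)c(C(=O)OC(C)(C)C)c1C(OCC)OCC
F3 | step 16 | 3-(benzyloxy)-2-[3-(tert-butoxycarbonyl)-2-(diethoxymethyl)-4,6-dihydroxy-5-methylphenoxy]-4-methoxy-6-methylbenzoic acid | OC(=O)c1c(C)cc(OC)c(OCc2ccccc2)c1Oc1c(O)c(C)c(O)c(C(=O)OC(C)(C)C)c1C(OCC)OCC
F4 | step 16 | benzyl-protected depsidone carrying tert-butyl ester and diethyl acetal on ring B | COc1cc(C)c2c(c1OCc1ccccc1)Oc1c(c(C)c(O)c(C(=O)OC(C)(C)C)c1C(OCC)OCC)OC2=O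
F5 | step 16 | depsidone with free ring A hydroxyl carrying tert-butyl ester and diethyl acetal on ring B | COc1cc(C)c2c(c1O)Oc1c(c(C)c(O)c(C(=O)OC(C)(C)C)c1C(OCC)OCC)OC2=O
F6 | step 16 | racemic hydroxyphthalide depsidone (racemate of 23) | COc1cc(C)c2c(c1O)Oc1c(c(C)c(O)c3c1C(O)OC3=O)OC2=O
F7 | step 11 | 4-(tert-butyldimethylsilyloxy)but-2-ynal | O=CC#CCO[Si](C)(C)C(C)(C)C
F8 | step 11 | allyl 3-(benzyloxy)-2-[2-{[(tert-butyldimethylsilyl)oxy]methyl}-3-formyl-4,6-dihydroxy-5-methylphenoxy]-4-methoxy-6-methylbenzoate | O=Cc1c(O)c(C)c(O)c(Oc2c(C(=O)OCC=C)c(C)cc(OC)c2OCc2ccccc2)c1CO[Si](C)(C)C(C)(C)C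
F9 | step 11 | 3-[2-[(allyloxy)carbonyl]-6-(benzyloxy)-5-methoxy-3-methylphenoxy]-2-{[(tert-butyldimethylsilyl)oxy]methyl}-4,6-dihydroxy-5-methylbenzoic acid | OC(=O)c1c(O)c(C)c(O)c(Oc2c(C(=O)OCC=C)c(C)cc(OC)c2OCc2ccccc2)c1CO[Si](C)(C)C(C)(C)C
F0 | step 9 | none | none
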